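**Retrosynthetic overview**
1. Target 20 ⇐ tris-MOM dihydrochalcone 19 ⇐ chalcone 17 by 1,4-reduction; 17 ⇐ aryl methyl ketone 14 + 4-methoxybenzaldehyde 15 by crossed aldol (Claisen–Schmidt) condensation, the key C–C bond.
2. Ketone 14 ⇐ dihydrobenzofuran 8 by two successive directed ortho-lithiations: prenyl at C5, then acetyl at C7.
3. Dihydrobenzofuran 7/8 ⇐ (R)-epoxide 5 by 5-exo phenoxide opening with inversion; 5 ⇐ Shi epoxidation of silylated 2-prenylphloroglucinol 4. The two ortho oxygens are equivalent, so ring closure has no regiochemical issue.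
4. 2-Prenylphloroglucinol 3 ⇐ phloroglucinol 1 + prenyl bromide 2.
5. Ring order: both benzene rings are bought; the dihydrofuran (step 4) is the only ring made.

Assumption: the stereocentre in the SMILES is read as (S) at C2 of the dihydrobenzofuran, and the D-fructose-derived Shi ketone, Stryker's reagent and N-methoxy-N-methylacetamide count as commercial.

**Step 1**
Reactants: 1 phloroglucinol (3 equiv); 2 prenyl bromide
Product: 3 2-(3-methylbut-2-en-1-yl)benzene-1,3,5-triol
Conditions: DBU (1 equiv), THF, 0 °C → rt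
Reagents that add atoms: none
Why: Phloroglucinol reacts through its phenoxide/keto tautomer as a carbon nucleophile (Friedel–Crafts-type C-allylation), and the excess of triol holds the reaction at mono-prenylation.

**Step 2**
Reactants: 3 2-(3-methylbut-2-en-1-yl)benzene-1,3,5-triol
Product: 4 1,3,5-tris(tert-butyldimethylsilyloxy)-2-(3-methylbut-2-en-1-yl)benzene
Conditions: TBSCl (3.6 equiv), imidazole, DMF, rt
Reagents that add atoms: tert-butyldimethylsilyl chloride, CC(C)(C)[Si](C)(C)Cl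
Why: Silyl ether formation masks the three phenols with fluoride-labile groups, so the electron-rich ring survives the dioxirane oxidation and the phenols can later be released under basic conditions.

**Step 3**
Reactants: 4 1,3,5-tris(tert-butyldimethylsilyloxy)-2-(3-methylbut-2-en-1-yl)benzene
Product: 5 (R)-3-[2,4,6-tris(tert-butyldimethylsilyloxy)benzyl]-2,2-dimethyloxirane
Conditions: D-fructose-derived Shi ketone (30 mol%), Oxone, K2CO3, Bu4NHSO4, MeCN/DMM, aq. Na2B4O7–EDTA buffer (pH ≈ 10.5), 0 °C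
Reagents that add atoms: potassium peroxymonosulfate (Oxone), [K+].[O-]S(=O)(=O)OO
Why: Shi asymmetric epoxidation, in which the chiral dioxirane attacks the trisubstituted alkene through the spiro transition state on the face that gives the (R)-epoxide, as for other 2-methyl-2-alkenes (typically about 90% ee).

**Step 4**
Reactants: 5 (R)-3-[2,4,6-tris(tert-butyldimethylsilyloxy)benzyl]-2,2-dimethyloxirane
Product: 7 (S)-2-(2-hydroxypropan-2-yl)-2,3-dihydrobenzofuran-4,6-diol, via epoxy triol 6 (not isolated)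
Conditions: TBAF (3.5 equiv), THF, 0 °C → rt; 1 M HCl work-up
Reagents that add atoms: none
Why: Fluoride desilylation frees the phenoxides, and either of the two equivalent ortho phenoxides opens the epoxide by 5-exo-tet SN2 attack at the secondary carbon with inversion, turning the (R)-epoxide carbon into the (S)-configured C2.

**Step 5**
Reactants: 7 (S)-2-(2-hydroxypropan-2-yl)-2,3-dihydrobenzofuran-4,6-diol
Product: 8 (S)-4,6-bis(methoxymethoxy)-2-[2-(methoxymethoxy)propan-2-yl]-2,3-dihydrobenzofuran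
Conditions: NaH (4 equiv), MOMCl (4 equiv), DMF, 0 °C → rt
Reagents that add atoms: chloromethyl methyl ether (MOMCl), COCCl
Why: Williamson-type O-alkylation of both phenoxides and the tertiary alkoxide gives acetals that direct lithiation, survive strong base and removes the acidic O–H groups.

**Step 6**
Reactants: 8 (S)-4,6-bis(methoxymethoxy)-2-[2-(methoxymethoxy)propan-2-yl]-2,3-dihydrobenzofuran; 2 prenyl bromide
Product: 10 (S)-4,6-bis(methoxymethoxy)-2-[2-(methoxymethoxy)propan-2-yl]-5-(3-methylbut-2-en-1-yl)-2,3-dihydrobenzofuran, via C5-aryllithium 9 (not isolated)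
Conditions: n-BuLi (1.2 equiv), THF, 0 °C, 1 h; CuI (10 mol%), then 2, −78 °C → rt
Reagents that add atoms: none
Why: Directed ortho-metalation, where C5–H between two chelating OMOM groups is lithiated in preference to C7–H (one OMOM plus the ring ether), followed by copper-catalysed SN2 allylation that gives the linear prenyl group.

**Step 7**
Reactants: 10 (S)-4,6-bis(methoxymethoxy)-2-[2-(methoxymethoxy)propan-2-yl]-5-(3-methylbut-2-en-1-yl)-2,3-dihydrobenzofuran; 11 N-methoxy-N-methylacetamide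
Product: 14 1-[(S)-4,6-bis(methoxymethoxy)-2-[2-(methoxymethoxy)propan-2-yl]-5-(3-methylbut-2-en-1-yl)-2,3-dihydrobenzofuran-7-yl]ethan-1-one, via C7-aryllithium 12 (not isolated), via lithium hemiaminal adduct 13 (not isolated)
Conditions: n-BuLi (1.3 equiv), TMEDA, THF, −78 → 0 °C; then 11, −78 °C → rt; H2O
Reagents that add atoms: none
Why: A second directed ortho-metalation at the only ring C–H left (flanked by 6-OMOM and O1) and Weinreb acylation, whose chelated tetrahedral adduct prevents over-addition.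

**Step 8**
Reactants: 14 1-[(S)-4,6-bis(methoxymethoxy)-2-[2-(methoxymethoxy)propan-2-yl]-5-(3-methylbut-2-en-1-yl)-2,3-dihydrobenzofuran-7-yl]ethan-1-one; 15 4-methoxybenzaldehyde
Product: 17 (E)-1-[(S)-4,6-bis(methoxymethoxy)-2-[2-(methoxymethoxy)propan-2-yl]-5-(3-methylbut-2-en-1-yl)-2,3-dihydrobenzofuran-7-yl]-3-(4-methoxyphenyl)prop-2-en-1-one, via aldol adduct 16 (not isolated)
Conditions: KOH (50% aq.), EtOH, rt, 24–48 h
Reagents that add atoms: none
Why: Claisen–Schmidt crossed aldol condensation, in which the methyl ketone enolate adds to the non-enolisable aldehyde and E1cB dehydration gives the (E)-chalcone; C2 carries no acidic proton and is untouched.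

**Step 9**
Reactants: 17 (E)-1-[(S)-4,6-bis(methoxymethoxy)-2-[2-(methoxymethoxy)propan-2-yl]-5-(3-methylbut-2-en-1-yl)-2,3-dihydrobenzofuran-7-yl]-3-(4-methoxyphenyl)prop-2-en-1-one
Product: 19 1-[(S)-4,6-bis(methoxymethoxy)-2-[2-(methoxymethoxy)propan-2-yl]-5-(3-methylbut-2-en-1-yl)-2,3-dihydrobenzofuran-7-yl]-3-(4-methoxyphenyl)propan-1-one, via copper enolate 18 (not isolated)
Conditions: [(Ph3P)CuH]6 (0.4 equiv), degassed H2O (5 equiv), benzene, rt, argon
Reagents that add atoms: none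
Why: Stryker conjugate reduction delivers hydride 1,4 to the enone only and water protonates the copper enolate, leaving the isolated trisubstituted prenyl alkene, the ketone and the acetals untouched.

**Step 10**
Reactants: 19 1-[(S)-4,6-bis(methoxymethoxy)-2-[2-(methoxymethoxy)propan-2-yl]-5-(3-methylbut-2-en-1-yl)-2,3-dihydrobenzofuran-7-yl]-3-(4-methoxyphenyl)propan-1-one
Product: 20 1-[(S)-4,6-dihydroxy-2-(2-hydroxypropan-2-yl)-5-(3-methylbut-2-en-1-yl)-2,3-dihydrobenzofuran-7-yl]-3-(4-methoxyphenyl)propan-1-one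
Conditions: 3 M aq. HCl/MeOH (1:5), 40 °C, monitored closely
Reagents that add atoms: none
Why: Acid-catalysed acetal solvolysis (transacetalisation to methanol) removes all three MOM groups under conditions mild enough to spare the prenyl group, the tertiary alcohol and the stereocentre.

**Compound list**
1 | phloroglucinol (benzene-1,3,5-triol) | Oc1cc(O)cc(O)c1 | starting material
2 | prenyl bromide (1-bromo-3-methylbut-2-ene) | CC(C)=CCBr | starting material
3 | 2-(3-methylbut-2-en-1-yl)benzene-1,3,5-triol | CC(C)=CCc1c(O)cc(O)cc1O | intermediate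
4 | 1,3,5-tris(tert-butyldimethylsilyloxy)-2-(3-methylbut-2-en-1-yl)benzene | CC(C)=CCc1c(O[Si](C)(C)C(C)(C)C)cc(O[Si](C)(C)C(C)(C)C)cc1O[Si](C)(C)C(C)(C)C | intermediate
5 | (R)-3-[2,4,6-tris(tert-butyldimethylsilyloxy)benzyl]-2,2-dimethyloxirane | CC1(C)O[C@@H]1Cc1c(O[Si](C)(C)C(C)(C)C)cc(O[Si](C)(C)C(C)(C)C)cc1O[Si](C)(C)C(C)(C)C | intermediate
6 | (R)-2-[(3,3-dimethyloxiran-2-yl)methyl]benzene-1,3,5-triol, present as its tetrabutylammonium phenoxide | CC1(C)O[C@@H]1Cc1c(O)cc(O)cc1O | intermediate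
7 | (S)-2-(2-hydroxypropan-2-yl)-2,3-dihydrobenzofuran-4,6-diol | CC(C)(O)[C@@H]1Cc2c(O)cc(O)cc2O1 | intermediate
8 | (S)-4,6-bis(methoxymethoxy)-2-[2-(methoxymethoxy)propan-2-yl]-2,3-dihydrobenzofuran | COCOC(C)(C)[C@@H]1Cc2c(OCOC)cc(OCOC)cc2O1 | intermediate
9 | C5-lithio derivative of 8 | COCOC(C)(C)[C@@H]1Cc2c(OCOC)c([Li])c(OCOC)cc2O1 | intermediate
10 | (S)-4,6-bis(methoxymethoxy)-2-[2-(methoxymethoxy)propan-2-yl]-5-(3-methylbut-2-en-1-yl)-2,3-dihydrobenzofuran | COCOC(C)(C)[C@@H]1Cc2c(OCOC)c(CC=C(C)C)c(OCOC)cc2O1 | intermediate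
11 | N-methoxy-N-methylacetamide | CON(C)C(C)=O | starting material
12 | C7-lithio derivative of 10 | COCOC(C)(C)[C@@H]1Cc2c(OCOC)c(CC=C(C)C)c(OCOC)c([Li])c2O1 | intermediate
13 | lithium hemiaminal adduct of 12 and 11 (new carbon unassigned) | COCOC(C)(C)[C@@H]1Cc2c(OCOC)c(CC=C(C)C)c(OCOC)c(C(C)(O[Li])N(C)OC)c2O1 | intermediate
14 | 1-[(S)-4,6-bis(methoxymethoxy)-2-[2-(methoxymethoxy)propan-2-yl]-5-(3-methylbut-2-en-1-yl)-2,3-dihydrobenzofuran-7-yl]ethan-1-one | COCOC(C)(C)[C@@H]1Cc2c(OCOC)c(CC=C(C)C)c(OCOC)c(C(C)=O)c2O1 | intermediate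
15 | 4-methoxybenzaldehyde | COc1ccc(C=O)cc1 | starting material
16 | 3-hydroxy-1-[(S)-4,6-bis(methoxymethoxy)-2-[2-(methoxymethoxy)propan-2-yl]-5-(3-methylbut-2-en-1-yl)-2,3-dihydrobenzofuran-7-yl]-3-(4-methoxyphenyl)propan-1-one (both carbinol epimers) | COCOC(C)(C)[C@@H]1Cc2c(OCOC)c(CC=C(C)C)c(OCOC)c(C(=O)CC(O)c3ccc(OC)cc3)c2O1 | intermediate
17 | (E)-1-[(S)-4,6-bis(methoxymethoxy)-2-[2-(methoxymethoxy)propan-2-yl]-5-(3-methylbut-2-en-1-yl)-2,3-dihydrobenzofuran-7-yl]-3-(4-methoxyphenyl)prop-2-en-1-one | COCOC(C)(C)[C@@H]1Cc2c(OCOC)c(CC=C(C)C)c(OCOC)c(C(=O)/C=C/c3ccc(OC)cc3)c2O1 | intermediate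
18 | copper(I) enolate of 19 (enolate geometry unassigned) | COCOC(C)(C)[C@@H]1Cc2c(OCOC)c(CC=C(C)C)c(OCOC)c(C(O[Cu])=CCc3ccc(OC)cc3)c2O1 | intermediate
19 | 1-[(S)-4,6-bis(methoxymethoxy)-2-[2-(methoxymethoxy)propan-2-yl]-5-(3-methylbut-2-en-1-yl)-2,3-dihydrobenzofuran-7-yl]-3-(4-methoxyphenyl)propan-1-one | COCOC(C)(C)[C@@H]1Cc2c(OCOC)c(CC=C(C)C)c(OCOC)c(C(=O)CCc3ccc(OC)cc3)c2O1 | intermediate
20 | 1-[(S)-4,6-dihydroxy-2-(2-hydroxypropan-2-yl)-5-(3-methylbut-2-en-1-yl)-2,3-dihydrobenzofuran-7-yl]-3-(4-methoxyphenyl)propan-1-one (CNP0150199.1) | COc1ccc(CCC(=O)c2c(O)c(CC=C(C)C)c(O)c3c2O[C@H](C(C)(C)O)C3)cc1 | target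

**Totals**
Total step count: 10. Longest linear sequence: 10 steps (1 → 20).

**Three steps most likely to fail**

Step 6 (site selectivity of the first lithiation, C5 against C7). The fallback sets out from 8 and comes back at 14. Electrophilic bromination of 8 with NBS (DMF, −20 °C) is expected to take the less hindered C7 position and gives (S)-7-bromo-4,6-bis(methoxymethoxy)-2-[2-(methoxymethoxy)propan-2-yl]-2,3-dihydrobenzofuran F3. Bromine–lithium exchange (n-BuLi, THF, −78 °C) and acetaldehyde give 1-[(S)-4,6-bis(methoxymethoxy)-2-[2-(methoxymethoxy)propan-2-yl]-2,3-dihydrobenzofuran-7-yl]ethan-1-ol F4. Its lithium alkoxide is lithiated with n-BuLi (2.2 equiv in all) at C5, now the only ring C–H, and allylated with 2 (CuI) to 1-[(S)-4,6-bis(methoxymethoxy)-2-[2-(methoxymethoxy)propan-2-yl]-5-(3-methylbut-2-en-1-yl)-2,3-dihydrobenzofuran-7-yl]ethan-1-ol F5. Dess–Martin oxidation then gives ketone 14, so step 7 is bypassed as well.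

Step 1 (modest yield, over-alkylation and O-alkylation in the direct C-prenylation). The fallback sets out from 1 and comes back at 3. Phloroglucinol is tris-protected (NaH, MOMCl, DMF) to 1,3,5-tris(methoxymethoxy)benzene F1. Lithiation between two OMOM groups (n-BuLi, THF, 0 °C) and copper-catalysed allylation with 2 give 1,3,5-tris(methoxymethoxy)-2-(3-methylbut-2-en-1-yl)benzene F2. Brief HCl/MeOH at rt removes the acetals and returns 3.

Step 9 (chemoselective reduction of the enone beside the prenyl alkene; possible over-reduction or incomplete conversion). The fallback sets out from 14 and comes back at 19. The kinetic lithium enolate of 14 (LiHMDS, THF, −78 °C) is alkylated with 4-methoxybenzyl bromide, so the saturated chain is formed by SN2 and no enone ever has to be reduced. No new compound arises on this way (none F0).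

**Further compounds**
F1 | step 1 | 1,3,5-tris(methoxymethoxy)benzene | COCOc1cc(OCOC)cc(OCOC)c1
F2 | step 1 | 1,3,5-tris(methoxymethoxy)-2-(3-methylbut-2-en-1-yl)benzene | COCOc1cc(OCOC)c(CC=C(C)C)c(OCOC)c1
F3 | step 6 | (S)-7-bromo-4,6-bis(methoxymethoxy)-2-[2-(methoxymethoxy)propan-2-yl]-2,3-dihydrobenzofuran | COCOC(C)(C)[C@@H]1Cc2c(OCOC)cc(OCOC)c(Br)c2O1
F4 | step 6 | 1-[(S)-4,6-bis(methoxymethoxy)-2-[2-(methoxymethoxy)propan-2-yl]-2,3-dihydrobenzofuran-7-yl]ethan-1-ol (both carbinol epimers) | COCOC(C)(C)[C@@H]1Cc2c(OCOC)cc(OCOC)c(C(C)O)c2O1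
F5 | step 6 | 1-[(S)-4,6-bis(methoxymethoxy)-2-[2-(methoxymethoxy)propan-2-yl]-5-(3-methylbut-2-en-1-yl)-2,3-dihydrobenzofuran-7-yl]ethan-1-ol (both carbinol epimers) | COCOC(C)(C)[C@@H]1Cc2c(OCOC)c(CC=C(C)C)c(OCOC)c(C(C)O)c2O1
F0 | step 9 | none | none
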